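**Assumptions:** the target has no stereocentre, so no stereocontrol is needed. The side chain is read as n-henicosyl (C21; target C28H48O4). 1-Bromohenicosane is taken as a catalogue compound.

**Retrosynthetic overview**
1. Target 9 comes from hydrolysis of the two vinylogous methyl esters of 2,5-dimethoxyquinone 7.
2. 7 comes from CAN oxidative demethylation of the hexasubstituted arene 6.
3. 6 comes from two successive directed ortho-lithiation/alkylations of 1,2,4,5-tetramethoxybenzene 1: first the C21 chain (1-bromohenicosane 2), then methyl (MeI).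
4. No ring is formed; the six-membered carbocycle is bought as 1.

**Route**

Step 1
Reactants: 1 1,2,4,5-tetramethoxybenzene; 2 1-bromohenicosane
Product: 4 3-henicosyl-1,2,4,5-tetramethoxybenzene, via (2,3,5,6-tetramethoxyphenyl)lithium 3 (not isolated)
Conditions: 1 (1.3 equiv), n-BuLi (1.3 equiv), TMEDA, THF, 0 °C, 1 h; then 2 (1.0 equiv), HMPA, 0 °C → rt, 16 h
Reagents that add atoms: none
Why: Directed ortho-metalation at the C–H flanked by two methoxy groups gives an aryllithium that displaces the primary bromide (SN2 alkylation, HMPA-accelerated), and excess 1 suppresses dialkylation.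

Step 2
Reactants: 4 3-henicosyl-1,2,4,5-tetramethoxybenzene
Product: 6 1-henicosyl-2,3,5,6-tetramethoxy-4-methylbenzene, via (4-henicosyl-2,3,5,6-tetramethoxyphenyl)lithium 5 (not isolated)
Conditions: n-BuLi (1.5 equiv), TMEDA, THF, 0 °C → rt, 2 h; then MeI (3 equiv), 0 °C → rt
Reagents that add atoms: iodomethane, CI
Why: A second directed ortho-metalation at the only remaining ring C–H (again between two OMe groups, so favoured over benzylic lithiation) is trapped by the small, highly reactive electrophile MeI.

Step 3
Reactants: 6 1-henicosyl-2,3,5,6-tetramethoxy-4-methylbenzene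
Product: 7 2-henicosyl-3,6-dimethoxy-5-methyl-1,4-benzoquinone
Conditions: CAN (2.5 equiv), MeCN/CH2Cl2/H2O, 0 °C → rt, 1 h
Reagents that add atoms: water, O
Why: CAN oxidative demethylation proceeds via the arene radical cation, water attacking two para methoxy-bearing carbons and methanol being expelled to give the 2,5-dimethoxy-p-quinone, while the saturated chain and methyl group are inert.

Step 4
Reactants: 7 2-henicosyl-3,6-dimethoxy-5-methyl-1,4-benzoquinone
Product: 9 2-henicosyl-3,6-dihydroxy-5-methyl-1,4-benzoquinone, via disodium quinone-bis(olate) 8 (not isolated)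
Conditions: 2 M aq NaOH, EtOH/THF, reflux, 3 h; then 2 M HCl to pH 1, recrystallise
Reagents that add atoms: sodium hydroxide, [Na+].[OH-]
Why: Hydroxide adds to each methoxy-bearing vinylogous-ester carbon and expels methoxide (addition–elimination), giving the stable dianion that is protonated to the target on acidification.

**Compound list**
1 | 1,2,4,5-tetramethoxybenzene | COc1cc(OC)c(OC)cc1OC | starting material
2 | 1-bromohenicosane | CCCCCCCCCCCCCCCCCCCCCBr | starting material
3 | (2,3,5,6-tetramethoxyphenyl)lithium | [Li]c1c(OC)c(OC)cc(OC)c1OC | intermediate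
4 | 3-henicosyl-1,2,4,5-tetramethoxybenzene | CCCCCCCCCCCCCCCCCCCCCc1c(OC)c(OC)cc(OC)c1OC | intermediate
5 | (4-henicosyl-2,3,5,6-tetramethoxyphenyl)lithium | [Li]c1c(OC)c(OC)c(CCCCCCCCCCCCCCCCCCCCC)c(OC)c1OC | intermediate
6 | 1-henicosyl-2,3,5,6-tetramethoxy-4-methylbenzene | CCCCCCCCCCCCCCCCCCCCCc1c(OC)c(OC)c(C)c(OC)c1OC | intermediate
7 | 2-henicosyl-3,6-dimethoxy-5-methyl-1,4-benzoquinone | CCCCCCCCCCCCCCCCCCCCCC1=C(OC)C(=O)C(C)=C(OC)C1=O | intermediate
8 | disodium 2-henicosyl-5-methyl-3,6-dioxocyclohexa-1,4-diene-1,4-bis(olate) | CCCCCCCCCCCCCCCCCCCCCC1=C([O-])C(=O)C(C)=C([O-])C1=O.[Na+].[Na+] | intermediate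
9 | 2-henicosyl-3,6-dihydroxy-5-methyl-1,4-benzoquinone (achiral) | CCCCCCCCCCCCCCCCCCCCCC1=C(O)C(=O)C(C)=C(O)C1=O | target

**Total step count:** 4
**Longest linear sequence:** 4

**Steps most likely to fail and fallbacks**

Step 1 (SN2 alkylation of a hindered aryllithium with a waxy C21 bromide; elimination and Li–Br exchange compete). The fallback sets out from 1 and comes back at 4. Commercial 1-henicosanol is oxidised (cat. TEMPO, PhI(OAc)2, CH2Cl2) to henicosanal F1. Compound 1 is lithiated as before to 3, which adds to F1 at −78 °C to give racemic 1-(2,3,5,6-tetramethoxyphenyl)henicosan-1-ol F2. Ionic hydrogenation (Et3SiH, TFA, CH2Cl2, 0 °C) removes the benzylic hydroxyl through the strongly stabilised benzylic cation, erases the transient stereocentre and delivers 4. The C–C bond is thus made by carbonyl addition instead of alkyl halide displacement.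

Step 3 (CAN can give some 4,5-dimethoxy-o-quinone isomer or over-oxidation, and 6 is poorly soluble in aqueous MeCN). The fallback sets out from 6 and comes back at 9, bypassing 7. Exhaustive demethylation with BBr3 (6 equiv, CH2Cl2, −78 °C → rt) gives 3-henicosyl-6-methylbenzene-1,2,4,5-tetrol F4. On aqueous work-up and stirring in EtOAc/aq NaHCO3 open to air, F4 autoxidises to the 2,5-dihydroxy-1,4-benzoquinone 9. This replaces oxidative demethylation plus hydrolysis by Lewis-acid ether cleavage plus aerobic oxidation.

Step 2 (second metalation at a fully flanked position may be incomplete, and unreacted 4 is hard to separate from 6). The fallback sets out from 4 and comes back at 6. Electrophilic bromination (NBS, anhydrous MeCN, 0 °C → rt) gives 1-bromo-4-henicosyl-2,3,5,6-tetramethoxybenzene F3, which is easily separated from 4. Suzuki–Miyaura methylation (trimethylboroxine, Pd(OAc)2/SPhos, K2CO3, dioxane/H2O, 100 °C) then gives 6. This replaces directed metalation/alkylation by SEAr halogenation and Pd cross-coupling.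

**Further compounds**
F1 | step 1 | henicosanal | CCCCCCCCCCCCCCCCCCCCC=O
F2 | step 1 | 1-(2,3,5,6-tetramethoxyphenyl)henicosan-1-ol (racemic) | CCCCCCCCCCCCCCCCCCCCC(O)c1c(OC)c(OC)cc(OC)c1OC
F3 | step 2 | 1-bromo-4-henicosyl-2,3,5,6-tetramethoxybenzene | CCCCCCCCCCCCCCCCCCCCCc1c(OC)c(OC)c(Br)c(OC)c1OC
F4 | step 3 | 3-henicosyl-6-methylbenzene-1,2,4,5-tetrol | CCCCCCCCCCCCCCCCCCCCCc1c(O)c(O)c(C)c(O)c1O
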